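(The numbers in the tables stem from a simulated flask for an exercise, noise included.)

The time to stop this flask at a chosen ratio of target to isomer of the product is reckoned here from the leak constant L, with a trade s and the last reading beside it.

| setting | north-east | south | flask |
|---|---|---|---|
| starting material | 1.3 M | 1.3 M | 1.3 M |
| partner | 1.8 equiv | 0.90 equiv | 1.80 equiv |
| free catalyst | 10 mol% | 10 mol% | 10 mol% |
| remark | the very flask that is asked about, followed so far | run made earlier |  |
| time |  |  | 50 min |

| run | time / min | target / % | isomer of the product / % |
|---|---|---|---|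
| north-east | 2.00 | 54.1 | 2.9 |
| north-east | 4.00 | 54.4 | 3.9 |
| north-east | 6.00 | 53.4 | 4.4 |
| north-east | 8.00 | 51.9 | 7.1 |
| north-east | 10.0 | 52.1 | 8.1 |
| south | 3.00 | 32.4 | 4.0 |
| south | 8.00 | 30.2 | 4.2 |
| south | 15.0 | 29.1 | 10.0 |
| south | 25.0 | 28.2 | 11.9 |
| south | 40.0 | 27.2 | 14.1 |

(each reading ± 1 percentage point)

- ratio of target to isomer of the product at 1.5 s
- ratio of target to isomer of the product at 80 s
- ratio of target to isomer of the product at 50 min

- what was read earlier has a scatter of 1 percentage point, one standard deviation

The north-east readings give a first L, and the south run gives the trade s, target lost per isomer gained: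

L(north-east) = 0.0122 min⁻¹

s = 0.515

With both held constant, target undergoes a pseudo-first-order decay at rate s·L from the last north-east reading, and isomer gains the target lost, divided by s. Over the remaining 40.0 min:

c(target) = 40.5 %, c(isomer) = 30.5 %, ratio 1.33

The weak link is L. Its window is 8.00 min, and late in the south run the leak reads lower, 0.00582 min⁻¹. The whole south run gives a longer average of the leak constant, isomer gained per minute per unit of target standing:

L = 0.00938 min⁻¹

c(target) = 42.9 %, c(isomer) = 25.9 %, ratio 1.66

Run back to zero time, north-east isomer reads 1.60 % against a scatter of 1 percentage point, so this reckoning commits to no ratio at 1.5 s or 80 s.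

The forecast gives 27, 20 and 1.45, the last below this reckoning's ratio, and adds: “South hints at slowing, so the ratio could run higher.”

The flask gives 86.6, 18.0 and 1.96.

    starting material + partner ⇌ target (K = 0.870 M⁻¹, k = 0.0147 M⁻¹ s⁻¹)
    starting material + partner ⇌ isomer of the product (K = 1.10 M⁻¹, k = 1.49 × 10⁻⁴ M⁻¹ s⁻¹)
    target + free catalyst ⇌ isomer of the product + free catalyst, rate k3*[free catalyst]*[target] forward; the back reaction follows from the equilibrium constant (k = 0.0133 M⁻¹ s⁻¹)
    partner + free catalyst → spent catalyst (k = 0.0155 M⁻¹ s⁻¹)

While free catalyst lasted, target turned into isomer over it, and the ratio fell from 86.6 at 1.5 s to 18.0 at 80 s; by 5.00 min the flask held 0.0853 % free and 99.9 % spent. With free catalyst at 0 % by 25.0 min, isomer formed from starting material and partner directly, beside a target balance whose relaxation half-life was 0.263 min at 50.0 min, and the flask's leak from 5.00 min to 50.0 min was 0.00769 min⁻¹ against L = 0.00938 min⁻¹. In the neighbour with 0.450 equiv of partner, L on its final 12.1 % target over 50 min makes 5.67 % isomer, and 9.24 % stood there at a ratio of 1.31.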